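**Retrosynthetic overview**
1. Target 27 ⇐ ester hydrolysis, CBS reduction of enone 25, and addition of the 2‑lithioalkene made from dihydro‑β‑ionone (cyclohexene ring bought) to aldehyde 20.
2. C6 quaternary centre ⇐ methyl transfer to the C6 peroxycarbenium ion formed by opening a temporary spiro‑tetrahydrofuran ring (not in the target); the opening also frees the three‑carbon arm.
3. C3 and Cα ⇐ anti‑SE2' addition of a chiral (E)‑crotylsilane to the C3 methoxy peroxyacetal, then cleavage of the new alkene to the acid.
4. 1,2‑Dioxane ⇐ ozonolytic ring expansion of cyclobutene 5: O–O is inserted into the ring C=C, so the four ring carbons become C3–C6 of the dioxane. Ring order: cyclobutene → 1,2‑dioxane plus spiro‑THF (same operation) → THF opened.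
5. Enabling feature: the strained C1=C2 bond of the cyclobutene ring of 5, whose two carbons stay tied by C3H2–C4H2 after cleavage (so they reclose through O–O to a six‑membered ring), and the 3‑hydroxypropyl arm on C1, placed to form a five‑membered ketal.

Key step: step 3

Remark: cyclobutanone, oxetane, (S)‑but‑3‑yn‑2‑ol, dihydro‑β‑ionone and the reagents named are taken as commercial; C3–C6 and Cα denote the dioxane carbons and the propanoate α‑carbon of the target.

**Step 1**
Reactants: 1 cyclobutanone
Product: 2 N'-cyclobutylidene-2,4,6-tri(propan-2-yl)benzenesulfonohydrazide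
Conditions: 2,4,6-(i-Pr)3C6H2SO2NHNH2, MeOH, HCl (cat.), 0 °C → rt
Reagents that add atoms: 2,4,6-tri(propan-2-yl)benzenesulfonohydrazide CC(C)c1cc(C(C)C)c(S(=O)(=O)NN)c(C(C)C)c1
Why: Hydrazone formation by condensation, with the ortho isopropyl groups blocking later ortho‑lithiation; no stereocentre.

**Step 2**
Reactants: 2 cyclobutanone trisylhydrazone; 3 oxetane
Product: 5 3-(cyclobut-1-en-1-yl)propan-1-ol, via cyclobut-1-en-1-yllithium 4 (not isolated)
Conditions: n-BuLi (2.1 equiv), THF, −78 → 0 °C; then 3, BF3·OEt2, −78 °C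
Reagents that add atoms: none
Why: Shapiro reaction (double deprotonation, loss of sulfinate and N2) should give the vinyllithium, which opens BF3‑activated oxetane by SN2 attack to install the 3‑hydroxypropyl arm; no stereocentre.

**Step 3**
Reactants: 5 3-(cyclobut-1-en-1-yl)propan-1-ol
Product: 8 8-methoxy-1,6,7-trioxaspiro[4.5]decane (racemic diastereomer mixture), via primary ozonide 6 (not isolated), via methoxy hydroperoxide aldehyde 7 (not isolated)
Conditions: O3, CH2Cl2/MeOH 4:1, −78 °C; N2 purge; then PPTS (10 mol %), −20 °C → rt (no reductant)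
Reagents that add atoms: ozone [O-][O+]=O; methanol CO
Why: Ozone adds to the strained ring C=C (1,3‑dipolar cycloaddition) and the primary ozonide cleaves (Criegee mechanism) in methanol to the methoxy hydroperoxide aldehyde, whose O–O–H adds to the aldehyde held four atoms away, so that the two former alkene carbons are rejoined through O–O and the four‑membered carbocycle becomes the six‑membered 1,2‑dioxane (net O–O insertion into C1=C2, driven by release of cyclobutene strain). PPTS then exchanges the ketal methoxy group for the pendant hydroxyl (spiro‑tetrahydrofuran) and the hemiperacetal OH for OMe. The closest known reaction type is the ozonolysis of cycloalkenes in alcohols to cyclic alkoxy peroxy acetals, combined with acid‑catalysed ketal exchange. Ring closures: the 1,2‑dioxane by 6‑exo‑trig addition of the hydroperoxide to the aldehyde carbonyl, the tetrahydrofuran by 5‑exo closure of the hydroxyl on the ketal carbon. The two new stereocentres (spiro C5 and acetal C8) are formed without control, which is intended, because both are ionised later (C8 in step 6, C5 in step 9). The step needs retention of the O–O bond, secured by the absence of any reductant and by only mild acid, and it needs no regiocontrol of the Criegee cleavage because both cleavage directions converge on 8.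

**Step 4**
Reactants: 9 (S)-but-3-yn-2-ol
Product: 10 (S,E)-4-[dimethyl(phenyl)silyl]but-3-en-2-ol
Conditions: PhMe2SiH, Pt2[(CH2=CHSiMe2)2O]3 (0.5 mol %), P(t-Bu)3 (1 mol %), THF, 0 °C → rt
Reagents that add atoms: dimethyl(phenyl)silane C[SiH](C)c1ccccc1
Why: Pt‑catalysed syn hydrosilylation (Chalk–Harrod mechanism) with a bulky phosphine should place silicon on the terminal carbon with E geometry, the carbinol stereocentre coming unchanged from the chiral pool.

**Step 5**
Reactants: 10 (S,E)-4-[dimethyl(phenyl)silyl]but-3-en-2-ol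
Product: 12 methyl (S,E)-3-[dimethyl(phenyl)silyl]hex-4-enoate, via mixed ketene acetal 11 (not isolated)
Conditions: MeC(OMe)3 (5 equiv), EtCO2H (5 mol %), PhMe, 110 °C, MeOH distilled off
Reagents that add atoms: trimethyl orthoacetate CC(OC)(OC)OC
Why: Johnson–Claisen rearrangement through a chair transition state with the carbinol methyl equatorial should transfer the C–O stereocentre suprafacially to the new C–Si stereocentre (S) and give the E alkene.

**Step 6**
Reactants: 8 8-methoxy-1,6,7-trioxaspiro[4.5]decane; 12 methyl (S,E)-3-[dimethyl(phenyl)silyl]hex-4-enoate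
Product: 14 methyl (3E,5S)-5-[(8S)-1,6,7-trioxaspiro[4.5]decan-8-yl]hex-3-enoate (both spiro epimers), via peroxycarbenium triflate 13 (not isolated)
Conditions: 12 (1.3 equiv), Me3SiOTf (0.3 equiv), CH2Cl2, −78 → −40 °C
Reagents that add atoms: none
Why: Me3SiOTf should ionise the exocyclic C8–OMe bond (the spiro ketal can only open reversibly and reclose) and the crotylsilane adds by anti‑SE2' (Hosomi–Sakurai type addition of an allylsilane to a peroxycarbenium ion) through an antiperiplanar open transition state with the ring lying over the crotyl hydrogen, so that the silane stereocentre sets the methyl‑bearing carbon (reagent control) and the syn topicity sets C8 as S.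

**Step 7**
Reactants: 14 methyl (3E,5S)-5-[(8S)-1,6,7-trioxaspiro[4.5]decan-8-yl]hex-3-enoate
Product: 16 (2R)-2-[(8S)-1,6,7-trioxaspiro[4.5]decan-8-yl]propanoic acid, via aldehyde 15 (not isolated)
Conditions: O3, CH2Cl2, −78 °C; Me2S; then NaClO2, NaH2PO4, 2-methylbut-2-ene, t-BuOH/H2O, 0 °C
Reagents that add atoms: ozone [O-][O+]=O; sodium chlorite [Na+].[O-]Cl=O
Why: Ozonolysis of the only C=C with a dimethyl sulfide work‑up that leaves the dialkyl peroxide intact, then Pinnick oxidation of the sensitive α‑methyl aldehyde without isolation under weakly acidic conditions that should avoid epimerisation and β‑elimination; no new stereocentre.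

**Step 8**
Reactants: 16 (2R)-2-[(8S)-1,6,7-trioxaspiro[4.5]decan-8-yl]propanoic acid
Product: 17 methyl (2R)-2-[(8S)-1,6,7-trioxaspiro[4.5]decan-8-yl]propanoate
Conditions: Me3SiCHN2, PhMe/MeOH 4:1, 0 °C
Reagents that add atoms: (trimethylsilyl)diazomethane C[Si](C)(C)C=[N+]=[N-]
Why: Neutral O‑methylation of the acid with the diazoalkane protects it for the organometallic steps; no stereocentre is touched.

**Step 9**
Reactants: 17 methyl (2R)-2-[(8S)-1,6,7-trioxaspiro[4.5]decan-8-yl]propanoate
Product: 19 methyl (2R)-2-[(3S,6R)-6-(3-hydroxypropyl)-6-methyl-1,2-dioxan-3-yl]propanoate, via ring-opened peroxycarbenium aluminate 18 (not isolated)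
Conditions: AlMe3 (4 equiv), CH2Cl2, −78 → −20 °C; aq. KNaC4H4O6
Reagents that add atoms: trimethylaluminium C[Al](C)C
Why: Proposed new method: AlMe3 should bind the more basic tetrahydrofuran oxygen of the spiro peroxyketal, heterolysis of that C–O bond gives a tertiary peroxycarbenium ion (alkoxide leaves in preference to peroxide, as in the known Lewis‑acid substitutions of alkyl peroxy ketals by allylsilanes and silyl ketene acetals, and methyl transfer from AlMe3 to ketal‑derived oxocarbenium ions is known for ordinary spiro and bicyclic ketals), and methyl is delivered axially through a chair‑like transition state to the half‑chair cation whose C3 substituent is pseudo‑equatorial, which places CH3 cis to the C3 side chain and the released 3‑hydroxypropyl arm trans (C6 = R), the spiro configuration being erased in the cation.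

**Step 10**
Reactants: 19 methyl (2R)-2-[(3S,6R)-6-(3-hydroxypropyl)-6-methyl-1,2-dioxan-3-yl]propanoate
Product: 20 methyl (2R)-2-[(3S,6S)-6-methyl-6-(3-oxopropyl)-1,2-dioxan-3-yl]propanoate
Conditions: Dess–Martin periodinane, CH2Cl2, 0 °C → rt
Reagents that add atoms: none
Why: Dess–Martin oxidation of the primary alcohol to the aldehyde under neutral conditions that dialkyl peroxides tolerate; no stereocentre is touched (the C6 descriptor changes by priority only).

**Step 11**
Reactants: 21 4-(2,6,6-trimethylcyclohex-1-en-1-yl)butan-2-one (dihydro-β-ionone)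
Product: 22 N'-[4-(2,6,6-trimethylcyclohex-1-en-1-yl)butan-2-ylidene]-2,4,6-tri(propan-2-yl)benzenesulfonohydrazide
Conditions: 2,4,6-(i-Pr)3C6H2SO2NHNH2, MeOH, HCl (cat.), rt
Reagents that add atoms: 2,4,6-tri(propan-2-yl)benzenesulfonohydrazide CC(C)c1cc(C(C)C)c(S(=O)(=O)NN)c(C(C)C)c1
Why: Hydrazone formation by condensation; no stereocentre.

**Step 12**
Reactants: 22 dihydro-β-ionone trisylhydrazone; 20 methyl (2R)-2-[(3S,6S)-6-methyl-6-(3-oxopropyl)-1,2-dioxan-3-yl]propanoate
Product: 24 methyl (2R)-2-[(3S,6R)-6-[3-hydroxy-4-methylidene-6-(2,6,6-trimethylcyclohex-1-en-1-yl)hexyl]-6-methyl-1,2-dioxan-3-yl]propanoate (both carbinol epimers), via alkenyllithium 23 (not isolated)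
Conditions: 22 (1.5 equiv), n-BuLi (3.1 equiv), TMEDA/THF, −78 → 0 °C; then 20, −78 °C
Reagents that add atoms: none
Why: Shapiro reaction with deprotonation at the methyl group should give the less substituted 2‑lithioalkene, which adds to the aldehyde at −78 °C faster than to the methyl ester or the dialkyl peroxide; the carbinol centre is formed without control and is erased in step 13.

**Step 13**
Reactants: 24 allylic alcohol (both carbinol epimers)
Product: 25 methyl (2R)-2-[(3S,6S)-6-methyl-6-[4-methylidene-3-oxo-6-(2,6,6-trimethylcyclohex-1-en-1-yl)hexyl]-1,2-dioxan-3-yl]propanoate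
Conditions: Dess–Martin periodinane, CH2Cl2, 0 °C
Reagents that add atoms: none
Why: Dess–Martin oxidation of the allylic alcohol to the α‑methylene ketone removes the uncontrolled carbinol centre without touching the peroxide or the alkenes.

**Step 14**
Reactants: 25 enone
Product: 26 methyl (2R)-2-[(3S,6R)-6-[(3R)-3-hydroxy-4-methylidene-6-(2,6,6-trimethylcyclohex-1-en-1-yl)hexyl]-6-methyl-1,2-dioxan-3-yl]propanoate
Conditions: (S)-2-methyl-CBS-oxazaborolidine (0.5 equiv), catecholborane (1.5 equiv), PhMe, −78 °C
Reagents that add atoms: none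
Why: Corey–Bakshi–Shibata reduction, in which the (S)‑oxazaborolidine–borane complex binds the ketone with the larger 2‑substituted alkenyl group away from the catalyst and delivers hydride to one face, should give the (R)‑allylic alcohol by reagent control, with 1,2‑reduction favoured at low temperature.

**Step 15**
Reactants: 26 methyl ester
Product: 27 (2R)-2-[(3S,6R)-6-[(3R)-3-hydroxy-4-methylidene-6-(2,6,6-trimethylcyclohex-1-en-1-yl)hexyl]-6-methyl-1,2-dioxan-3-yl]propanoic acid
Conditions: LiOH, THF/H2O 3:1, 0 °C → rt; then 1 M HCl to pH 3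
Reagents that add atoms: lithium hydroxide [Li+].[OH-]
Why: Saponification of the methyl ester under mild conditions that the dialkyl peroxide and the allylic alcohol should survive; no stereocentre is changed.

**Compound list**
1 | cyclobutanone | O=C1CCC1 | starting material
2 | N'-cyclobutylidene-2,4,6-tri(propan-2-yl)benzenesulfonohydrazide | CC(C)c1cc(C(C)C)c(S(=O)(=O)NN=C2CCC2)c(C(C)C)c1 | intermediate
3 | oxetane | C1COC1 | starting material
4 | cyclobut-1-en-1-yllithium | [Li]C1=CCC1 | intermediate
5 | 3-(cyclobut-1-en-1-yl)propan-1-ol | OCCCC1=CCC1 | intermediate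
6 | 3-(2,3,4-trioxabicyclo[3.2.0]heptan-1-yl)propan-1-ol (primary ozonide) | OCCCC12CCC1OOO2 | intermediate
7 | 4-hydroperoxy-7-hydroxy-4-methoxyheptanal | OCCCC(OC)(OO)CCC=O | intermediate
8 | 8-methoxy-1,6,7-trioxaspiro[4.5]decane (racemic diastereomer mixture) | COC1CCC2(CCCO2)OO1 | intermediate
9 | (S)-but-3-yn-2-ol | C[C@H](O)C#C | starting material
10 | (S,E)-4-[dimethyl(phenyl)silyl]but-3-en-2-ol | C[C@H](O)/C=C/[Si](C)(C)c1ccccc1 | intermediate
11 | (S,E)-[3-(1-methoxyethenyloxy)but-1-en-1-yl]dimethyl(phenyl)silane (mixed ketene acetal) | C=C(OC)O[C@@H](C)/C=C/[Si](C)(C)c1ccccc1 | intermediate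
12 | methyl (S,E)-3-[dimethyl(phenyl)silyl]hex-4-enoate | C/C=C/[C@H](CC(=O)OC)[Si](C)(C)c1ccccc1 | intermediate
13 | 1,6,7-trioxaspiro[4.5]decan-8-ylium trifluoromethanesulfonate (peroxycarbenium triflate) | [CH+]1CCC2(CCCO2)OO1.[O-]S(=O)(=O)C(F)(F)F | intermediate
14 | methyl (3E,5S)-5-[(8S)-1,6,7-trioxaspiro[4.5]decan-8-yl]hex-3-enoate (both spiro epimers) | C1COC2(C1)CC[C@@H]([C@@H](C)/C=C/CC(=O)OC)OO2 | intermediate
15 | (2R)-2-[(8S)-1,6,7-trioxaspiro[4.5]decan-8-yl]propanal | C1COC2(C1)CC[C@@H]([C@@H](C)C=O)OO2 | intermediate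
16 | (2R)-2-[(8S)-1,6,7-trioxaspiro[4.5]decan-8-yl]propanoic acid | C1COC2(C1)CC[C@@H]([C@@H](C)C(=O)O)OO2 | intermediate
17 | methyl (2R)-2-[(8S)-1,6,7-trioxaspiro[4.5]decan-8-yl]propanoate | C1COC2(C1)CC[C@@H]([C@@H](C)C(=O)OC)OO2 | intermediate
18 | ring-opened C6 peroxycarbenium ion with trimethylaluminate alkoxide (zwitterion) | C[Al-](C)(C)OCCC[C+]1CC[C@@H]([C@@H](C)C(=O)OC)OO1 | intermediate
19 | methyl (2R)-2-[(3S,6R)-6-(3-hydroxypropyl)-6-methyl-1,2-dioxan-3-yl]propanoate | OCCC[C@]1(C)CC[C@@H]([C@@H](C)C(=O)OC)OO1 | intermediate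
20 | methyl (2R)-2-[(3S,6S)-6-methyl-6-(3-oxopropyl)-1,2-dioxan-3-yl]propanoate | O=CCC[C@]1(C)CC[C@@H]([C@@H](C)C(=O)OC)OO1 | intermediate
21 | 4-(2,6,6-trimethylcyclohex-1-en-1-yl)butan-2-one | CC(=O)CCC1=C(C)CCCC1(C)C | starting material
22 | N'-[4-(2,6,6-trimethylcyclohex-1-en-1-yl)butan-2-ylidene]-2,4,6-tri(propan-2-yl)benzenesulfonohydrazide | CC(CCC1=C(C)CCCC1(C)C)=NNS(=O)(=O)c1c(C(C)C)cc(C(C)C)cc1C(C)C | intermediate
23 | [4-(2,6,6-trimethylcyclohex-1-en-1-yl)but-1-en-2-yl]lithium | [Li]C(=C)CCC1=C(C)CCCC1(C)C | intermediate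
24 | methyl (2R)-2-[(3S,6R)-6-[3-hydroxy-4-methylidene-6-(2,6,6-trimethylcyclohex-1-en-1-yl)hexyl]-6-methyl-1,2-dioxan-3-yl]propanoate (both carbinol epimers) | C=C(CCC1=C(C)CCCC1(C)C)C(O)CC[C@]1(C)CC[C@@H]([C@@H](C)C(=O)OC)OO1 | intermediate
25 | methyl (2R)-2-[(3S,6S)-6-methyl-6-[4-methylidene-3-oxo-6-(2,6,6-trimethylcyclohex-1-en-1-yl)hexyl]-1,2-dioxan-3-yl]propanoate | C=C(CCC1=C(C)CCCC1(C)C)C(=O)CC[C@]1(C)CC[C@@H]([C@@H](C)C(=O)OC)OO1 | intermediate
26 | methyl (2R)-2-[(3S,6R)-6-[(3R)-3-hydroxy-4-methylidene-6-(2,6,6-trimethylcyclohex-1-en-1-yl)hexyl]-6-methyl-1,2-dioxan-3-yl]propanoate | C=C(CCC1=C(C)CCCC1(C)C)[C@H](O)CC[C@]1(C)CC[C@@H]([C@@H](C)C(=O)OC)OO1 | intermediate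
27 | (2R)-2-[(3S,6R)-6-[(3R)-3-hydroxy-4-methylidene-6-(2,6,6-trimethylcyclohex-1-en-1-yl)hexyl]-6-methyl-1,2-dioxan-3-yl]propanoic acid | C=C(CCC1=C(C)CCCC1(C)C)[C@H](O)CC[C@]1(C)CC[C@@H]([C@@H](C)C(=O)O)OO1 | target

**Totals**
Total step count: 15. Longest linear sequence: 12 steps (steps 1, 2, 3, 6, 7, 8, 9, 10, 12, 13, 14, 15).

**Steps most likely to fail**

Step 9 (proposed new method). The organoaluminium may reduce or fragment the O–O bond before the C–O bond ionises. Methyl may also be delivered within a tight ion pair, which would erode the axial‑attack preference and the facial selectivity at C6. Fallback with known chemistry, setting out from 17 and coming back at 19: the spiro ketal is opened by the known Lewis‑acid substitution of peroxy ketals with a silyl ketene acetal, here 1‑tert‑butoxy‑1‑(tert‑butyldimethylsilyloxy)ethene with Me3SiOTf in CH2Cl2 at −78 °C. By the same axial attack this should give the tert‑butyl ester silyl ether F1, with the acetate arm cis to the C3 side chain. Me3SiOTf/2,6‑lutidine followed by aqueous work‑up cleaves the tert‑butyl ester to the acid F2. Coupling with 1‑hydroxypyridine‑2(1H)‑thione (EDC·HCl) gives the Barton ester F3. Photolysis with t‑BuSH in excess, so that hydrogen transfer outruns epoxide formation from the β‑peroxy radical, should give the methyl compound as its silyl ether F4 by Barton reductive decarboxylation. HF·pyridine then returns 19.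

Step 6. The spiro ketal carbon may ionise in competition, so that the silane attacks C5, and the simple syn/anti diastereoselection may erode because the cyclic cation carries no strong steric bias. Fallback, setting out from 8 and coming back at 16: the chlorotitanium enolate of (S)‑4‑benzyl‑3‑propanoyl‑1,3‑oxazolidin‑2‑one (TiCl4, i‑Pr2NEt, CH2Cl2, −78 °C) is combined with 8 and SnCl4. The chelated Z‑enolate fixes Cα through the auxiliary, and the ring of the cation should again lie over the enolate hydrogen (syn), giving the imide F5. LiOH/H2O2 in THF/H2O at 0 °C cleaves the auxiliary and gives 16.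

Step 3. Acid may expel hydrogen peroxide from the hydroperoxy ketal, the ketal exchange may stay incomplete, or the ozonide may form intramolecularly in competition; each would give peroxide‑free spiroketal or mixtures of open and cyclic peroxy acetals. Fallback, setting out from 5 and coming back at 8: ozonolysis in pure CH2Cl2 at −78 °C (no alcohol) should give the isolable bicyclic ozonide F6. PPTS in CH2Cl2 then lets the pendant hydroxyl open the tertiary bridgehead C–O bond to the spiro hemiperacetal F7. MeOH with HC(OMe)3 and PPTS converts the hemiperacetal OH to OMe and returns 8.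

**Further compounds**
F1 | step 9 | methyl (2R)-2-[(3S)-6-(2-tert-butoxy-2-oxoethyl)-6-[3-(tert-butyldimethylsilyloxy)propyl]-1,2-dioxan-3-yl]propanoate, acetate arm cis to the C3 side chain | CC(C)(C)[Si](C)(C)OCCC[C@]1(CC(=O)OC(C)(C)C)CC[C@@H]([C@@H](C)C(=O)OC)OO1
F2 | step 9 | 2-[(6S)-3-[3-(tert-butyldimethylsilyloxy)propyl]-6-[(2R)-1-methoxy-1-oxopropan-2-yl]-1,2-dioxan-3-yl]acetic acid, same ring configuration as F1 | CC(C)(C)[Si](C)(C)OCCC[C@]1(CC(=O)O)CC[C@@H]([C@@H](C)C(=O)OC)OO1
F3 | step 9 | 2-thioxopyridin-1(2H)-yl ester of F2 (Barton ester) | CC(C)(C)[Si](C)(C)OCCC[C@]1(CC(=O)ON2C=CC=CC2=S)CC[C@@H]([C@@H](C)C(=O)OC)OO1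
F4 | step 9 | methyl (2R)-2-[(3S,6R)-6-[3-(tert-butyldimethylsilyloxy)propyl]-6-methyl-1,2-dioxan-3-yl]propanoate | CC(C)(C)[Si](C)(C)OCCC[C@]1(C)CC[C@@H]([C@@H](C)C(=O)OC)OO1
F5 | step 6 | (4S)-4-benzyl-3-[(2R)-2-[(8S)-1,6,7-trioxaspiro[4.5]decan-8-yl]propanoyl]-1,3-oxazolidin-2-one | O=C1OC[C@H](Cc2ccccc2)N1C(=O)[C@H](C)[C@@H]1CCC2(CCCO2)OO1
F6 | step 3 | 3-(2,3,7-trioxabicyclo[2.2.1]heptan-1-yl)propan-1-ol | OCCCC12CCC(OO1)O2
F7 | step 3 | 1,6,7-trioxaspiro[4.5]decan-8-ol | OC1CCC2(CCCO2)OO1
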